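The cyclopentenone is cut on both sides of its C2=C3 alkene: these two CH carbons come from acetylene, inserted in one operation between the two carbonyl carbons of an open-chain, enantiopure β-keto imide. A titanacyclopropene (acetylene as a cis-vinylene 1,2-dianion) adds to the ketone, creating the oxygenated quaternary centre C1 under chelate control by the neighbouring pentenyl-bearing centre (the later C5), and then displaces the oxazolidinone at the imide carbonyl (the later C4), closing the ring and releasing the auxiliary. The step exploits the 1,3-relationship of the ring ketone C4 and the tertiary carbinol C1 across C5. Evans acylation provides the precursor; acetylation and enzymatic ester hydrolysis finish the route.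

Key step: step 4

Remark: the target is read as 8-[(1R,5R)-1-acetoxy-4-oxo-5-[(2Z)-pent-2-en-1-yl]cyclopent-2-en-1-yl]octanoic acid (pentenyl cis to acetoxy); acetylene is counted as a numbered starting material, and compounds 1, 3 and 6 are taken as purchasable.

Step 1
Reactants: 1 (4Z)-hept-4-enal
Product: 2 (4Z)-hept-4-enoic acid
Conditions: NaClO2, NaH2PO4, 2-methyl-2-butene, t-BuOH/H2O, 0 °C → rt
Reagents that add atoms: NaClO2 (sodium chlorite) [Na+].[O-]Cl=O
Why: Pinnick oxidation should convert the aldehyde into the acid while 2-methyl-2-butene scavenges hypochlorous acid, so the Z-alkene is neither chlorinated nor isomerised; no stereocentre is formed.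

Step 2
Reactants: 2 (4Z)-hept-4-enoic acid; 3 (4S)-4-benzyl-1,3-oxazolidin-2-one
Product: 5 (4S)-4-benzyl-3-[(4Z)-hept-4-enoyl]-1,3-oxazolidin-2-one, via mixed pivalic anhydride 4 (not isolated)
Conditions: PivCl, Et3N, THF, −20 °C; then LiCl, 3, −20 °C → rt
Reagents that add atoms: none
Why: N-acylation of the oxazolidinone through the mixed pivalic anhydride (LiCl/Et3N activation) should occur at the unhindered heptenoyl carbonyl and leaves the auxiliary stereocentre untouched.

Step 3
Reactants: 5 (4S)-4-benzyl-3-[(4Z)-hept-4-enoyl]-1,3-oxazolidin-2-one; 6 methyl 9-chloro-9-oxononanoate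
Product: 8 methyl (10R,12Z)-10-{[(4S)-4-benzyl-2-oxo-1,3-oxazolidin-3-yl]carbonyl}-9-oxopentadec-12-enoate, via lithium Z-enolate 7 (not isolated)
Conditions: LiN(iPr)2, THF, −78 °C; then 6, −78 °C; AcOH, −78 °C
Reagents that add atoms: none
Why: Evans C-acylation of the chelated lithium Z-enolate should take place on the face opposite the benzyl group, which sets the (10R) centre, and 1,3-allylic strain makes the β-keto imide slow to enolise, so the centre should survive isolation.

Step 4
Reactants: 8 methyl (10R,12Z)-10-{[(4S)-4-benzyl-2-oxo-1,3-oxazolidin-3-yl]carbonyl}-9-oxopentadec-12-enoate; 9 acetylene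
Product: 12 methyl 8-[(1R,5R)-1-hydroxy-4-oxo-5-[(2Z)-pent-2-en-1-yl]cyclopent-2-en-1-yl]octanoate, via titanacyclopropene 10 (not isolated), via oxatitanacyclopentene 11 (not isolated)
Conditions: Ti(OiPr)4, 9 (THF solution), Et2O, −78 °C; c-C5H9MgCl (2 equiv per Ti), −78 → −40 °C; then 8, −78 → −20 °C; aq NH4Cl
Reagents that add atoms: none
Why: Proposed new method: acetylene displaces cyclopentene from the divalent-titanium alkene complex to give titanacyclopropene 10, whose two Ti–C bonds behave as a cis-vinylene 1,2-dianion; the ketone carbonyl of chelated 8 inserts into one Ti–C bond (ring bond C1–C2) to give oxatitanacyclopentene 11, and the remaining alkenyl–Ti bond then adds to the exocyclic imide carbonyl and expels the oxazolidinone (ring bond C3–C4), the titanium ending tetravalent. The closest known reaction types are the addition of titanium alkoxide–alkyne complexes of internal or silyl alkynes to ketones, their intramolecular nucleophilic acyl substitution, and their two-fold carbonyl addition to 1,3-dicarbonyl compounds; parent acetylene and an enolisable β-keto imide lie outside that scope. The cyclopentenone is closed by a 5-exo-trig acyl substitution, the whole being a formal (3+2) annulation. The new quaternary carbinol centre C1 (R) is controlled by the existing C5 centre: in the six-membered titanium (or magnesium) chelate of the two carbonyl oxygens the alkyne carbon is delivered to the ketone face anti to the pentenyl group, which places OH cis to pentenyl, while C5 itself should be preserved because the β-keto imide is slow to enolise and the titanium reagent is weakly basic and strongly carbonyl-philic. The step needs chemoselectivity for ketone, then imide, over the remote methyl ester, which the order of carbonyl electrophilicity at −78 °C and the slowness of intermolecular acyl substitution by alkenyltitanium species should secure; regioselectivity is not an issue with the symmetrical alkyne.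

Step 5
Reactants: 12 methyl 8-[(1R,5R)-1-hydroxy-4-oxo-5-[(2Z)-pent-2-en-1-yl]cyclopent-2-en-1-yl]octanoate
Product: 13 methyl 8-[(1R,5R)-1-acetoxy-4-oxo-5-[(2Z)-pent-2-en-1-yl]cyclopent-2-en-1-yl]octanoate
Conditions: Ac2O, Sc(OTf)3 (5 mol %), MeCN, −20 °C
Reagents that add atoms: acetic anhydride CC(=O)OC(C)=O
Why: Lewis acid-catalysed O-acetylation of the hindered tertiary alcohol should occur at oxygen without C–O cleavage (the 4-oxocyclopentenyl cation is strongly destabilised), so both stereocentres are retained, and the non-basic low-temperature conditions should avoid retro-aldol opening.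

Step 6
Reactants: 13 methyl 8-[(1R,5R)-1-acetoxy-4-oxo-5-[(2Z)-pent-2-en-1-yl]cyclopent-2-en-1-yl]octanoate
Product: 14 8-[(1R,5R)-1-acetoxy-4-oxo-5-[(2Z)-pent-2-en-1-yl]cyclopent-2-en-1-yl]octanoic acid
Conditions: pig liver esterase, phosphate buffer pH 7.0/acetone, 25 °C
Reagents that add atoms: water O
Why: Enzymatic ester hydrolysis (carboxylesterase) should cleave the unhindered primary methyl ester at neutral pH, while the tertiary acetate is not accepted by the enzyme and the base-sensitive β-acetoxy enone is never exposed to hydroxide.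

Compound list
1 | (4Z)-hept-4-enal | CC/C=C\CCC=O | starting material
2 | (4Z)-hept-4-enoic acid | CC/C=C\CCC(=O)O | intermediate
3 | (4S)-4-benzyl-1,3-oxazolidin-2-one | O=C1N[C@@H](Cc2ccccc2)CO1 | starting material
4 | (4Z)-hept-4-enoic pivalic anhydride (not isolated) | CC/C=C\CCC(=O)OC(=O)C(C)(C)C | intermediate
5 | (4S)-4-benzyl-3-[(4Z)-hept-4-enoyl]-1,3-oxazolidin-2-one | CC/C=C\CCC(=O)N1[C@@H](Cc2ccccc2)COC1=O | intermediate
6 | methyl 9-chloro-9-oxononanoate | COC(=O)CCCCCCCC(=O)Cl | starting material
7 | lithium (Z)-enolate of 5 (not isolated) | CC/C=C\C/C=C(\[O-])N1[C@@H](Cc2ccccc2)COC1=O.[Li+] | intermediate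
8 | methyl (10R,12Z)-10-{[(4S)-4-benzyl-2-oxo-1,3-oxazolidin-3-yl]carbonyl}-9-oxopentadec-12-enoate | CC/C=C\C[C@H](C(=O)CCCCCCCC(=O)OC)C(=O)N1[C@@H](Cc2ccccc2)COC1=O | intermediate
9 | acetylene | C#C | starting material
10 | titanacyclopropene (η2-C2H2)Ti(OiPr)2 (not isolated) | CC(C)O[Ti]1(OC(C)C)C=C1 | intermediate
11 | oxatitanacyclopentene from addition of 10 to the ketone of 8, carbinol carbon configured as in 12 (not isolated) | CC(C)O[Ti]1(OC(C)C)O[C@@](CCCCCCCC(=O)OC)([C@@H](C/C=C\CC)C(=O)N2[C@@H](Cc3ccccc3)COC2=O)C=C1 | intermediate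
12 | methyl 8-[(1R,5R)-1-hydroxy-4-oxo-5-[(2Z)-pent-2-en-1-yl]cyclopent-2-en-1-yl]octanoate | CC/C=C\C[C@H]1C(=O)C=C[C@@]1(CCCCCCCC(=O)OC)O | intermediate
13 | methyl 8-[(1R,5R)-1-acetoxy-4-oxo-5-[(2Z)-pent-2-en-1-yl]cyclopent-2-en-1-yl]octanoate | CC/C=C\C[C@H]1C(=O)C=C[C@@]1(CCCCCCCC(=O)OC)OC(C)=O | intermediate
14 | 8-[(1R,5R)-1-acetoxy-4-oxo-5-[(2Z)-pent-2-en-1-yl]cyclopent-2-en-1-yl]octanoic acid | CC/C=C\C[C@H]1C(=O)C=C[C@@]1(CCCCCCCC(=O)O)OC(C)=O | target

Total step count: 6. Longest linear sequence: 6 steps (1 → 14).

Steps most likely to fail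

Step 4 (Proposed new method). The titanium–carbon bonds may be protonated by acetylene or by the β-keto imide, acetylene may oligomerise at titanium, the sequence may stall after the first carbon–carbon bond, or the facial selectivity at the ketone may be poor. The fallback uses known chemistry and closes the ring by olefin metathesis; it sets out from 8 and comes back at 12. Chelation-controlled addition of CH2=CHMgBr in the presence of MgBr2·OEt2 (CH2Cl2/THF, −78 °C) should give the tertiary allylic alcohol methyl (9R,10R,12Z)-10-{[(4S)-4-benzyl-2-oxo-1,3-oxazolidin-3-yl]carbonyl}-9-ethenyl-9-hydroxypentadec-12-enoate F1. Transamidation with AlMe3/MeNH(OMe)·HCl (CH2Cl2, −20 °C) should release the auxiliary and give the Weinreb amide methyl (9R,10R,12Z)-9-ethenyl-9-hydroxy-10-[methoxy(methyl)carbamoyl]pentadec-12-enoate F2. CH2=CHMgBr (THF, −78 °C) should then give the hydroxy dienone methyl (9R,10R,12Z)-9-ethenyl-9-hydroxy-10-(prop-2-enoyl)pentadec-12-enoate F3. Ring-closing metathesis with the second-generation Grubbs catalyst (CH2Cl2, 40 °C) should join the two terminal vinyl groups and return to 12; the internal Z-alkene is expected to react more slowly than the terminal ones.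

Step 3. The enolate may be acylated at oxygen, the product may exchange a proton with unreacted enolate, and the new stereocentre may epimerise during work-up or on silica. The fallback sets the same centre by an aldol reaction and then oxidises; it sets out from 2 (through 4) and comes back at 12. Acylation of purchased (4R)-4-benzyl-1,3-oxazolidin-2-one as in step 2 should give (4R)-4-benzyl-3-[(4Z)-hept-4-enoyl]-1,3-oxazolidin-2-one F4. The boron syn-aldol reaction (Bu2BOTf, iPr2NEt, CH2Cl2, −78 → 0 °C) with purchased methyl 9-oxononanoate should give methyl (9S,10R,12Z)-10-{[(4R)-4-benzyl-2-oxo-1,3-oxazolidin-3-yl]carbonyl}-9-hydroxypentadec-12-enoate F5, the (10R) centre being set in a Zimmerman–Traxler transition state. Oxidation of the carbinol with Dess–Martin periodinane (CH2Cl2, NaHCO3) should give methyl (10R,12Z)-10-{[(4R)-4-benzyl-2-oxo-1,3-oxazolidin-3-yl]carbonyl}-9-oxopentadec-12-enoate F6. This compound differs from 8 only in the auxiliary, which is expelled when it is submitted to step 4, so the route is rejoined at 12.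

Step 5. Under the Lewis acid the β-hydroxy ketone may open by retro-aldol cleavage or lose water, or the hindered tertiary alcohol may acylate incompletely. The fallback acetylates the metal alkoxide instead of the free alcohol; it sets out from 8 and comes back at 13. After the annulation of step 4 is complete and before any protic quench, acetyl chloride (excess, −40 → 0 °C) is added to the flask so that the tertiary titanium alkoxide is O-acetylated directly. No new compound is involved.

Further compounds
F1 | step 4 | methyl (9R,10R,12Z)-10-{[(4S)-4-benzyl-2-oxo-1,3-oxazolidin-3-yl]carbonyl}-9-ethenyl-9-hydroxypentadec-12-enoate | CC/C=C\C[C@H]([C@](O)(C=C)CCCCCCCC(=O)OC)C(=O)N1[C@@H](Cc2ccccc2)COC1=O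
F2 | step 4 | methyl (9R,10R,12Z)-9-ethenyl-9-hydroxy-10-[methoxy(methyl)carbamoyl]pentadec-12-enoate | CC/C=C\C[C@H]([C@](O)(C=C)CCCCCCCC(=O)OC)C(=O)N(C)OC
F3 | step 4 | methyl (9R,10R,12Z)-9-ethenyl-9-hydroxy-10-(prop-2-enoyl)pentadec-12-enoate | CC/C=C\C[C@H]([C@](O)(C=C)CCCCCCCC(=O)OC)C(=O)C=C
F4 | step 3 | (4R)-4-benzyl-3-[(4Z)-hept-4-enoyl]-1,3-oxazolidin-2-one | CC/C=C\CCC(=O)N1[C@H](Cc2ccccc2)COC1=O
F5 | step 3 | methyl (9S,10R,12Z)-10-{[(4R)-4-benzyl-2-oxo-1,3-oxazolidin-3-yl]carbonyl}-9-hydroxypentadec-12-enoate | CC/C=C\C[C@H]([C@@H](O)CCCCCCCC(=O)OC)C(=O)N1[C@H](Cc2ccccc2)COC1=O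
F6 | step 3 | methyl (10R,12Z)-10-{[(4R)-4-benzyl-2-oxo-1,3-oxazolidin-3-yl]carbonyl}-9-oxopentadec-12-enoate | CC/C=C\C[C@H](C(=O)CCCCCCCC(=O)OC)C(=O)N1[C@H](Cc2ccccc2)COC1=O
F0 | step 5 | none | none
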